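The runs were computed for an exercise; noise was put on by code.

The easy step comes first: in the autumn run, with 0.070 mM of free catalyst, the reading at 0.250 min already holds nearly all of the charge as open intermediate plus target, so the question is how fast open intermediate passes on to target.

| setting | autumn | midnight | noon | Sunday's | Tuesday's | Friday's | Monday's |
|---|---|---|---|---|---|---|---|
| substrate | 5 mM | 5 mM | 10 mM | 5.0 mM | 5.0 mM | 5.0 mM | 5.0 mM |
| gas | 0.83 mM (held) | 0.83 mM (held) | 0.83 mM (held) | 0.83 mM (held) | 0.83 mM (held) | 0.83 mM (held) | 0.83 mM (held) |
| free catalyst | 0.070 mM | 0.28 mM | 0.14 mM | 0.14 mM | 0.14 mM | 0.14 mM | 0.14 mM |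
| temperature | 42 °C | 59 °C | 42 °C | 35 °C |  | 65 °C | 50 °C |
| remark | run made earlier | run made earlier | run made earlier |  | at 35 °C until 2.0 min, from then on at 65 °C |  |  |
| time |  |  |  | 2.5 min | 2.5 min | 2.5 min | 2.5 min |

autumn run (percent of the substrate charged)

| time / min | open intermediate / % | target / % |
|---|---|---|
| 0.250 | 96.0 | 3.0 |
| 0.500 | 91.5 | 9.4 |
| 1.33 | 75.5 | 24.8 |
| 3.00 | 53.0 | 48.7 |

midnight run (percent of the substrate charged)

| time / s | open intermediate / % | target / % |
|---|---|---|
| 10.0 | 79.3 | 17.3 |
| 25.0 | 57.5 | 44.4 |
| 60.0 | 23.6 | 76.9 |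

noon run (percent of the substrate charged)

| time / min | open intermediate / % | target / % |
|---|---|---|
| 0.417 | 87.0 | 13.2 |
| 1.00 | 69.2 | 28.7 |
| 2.00 | 47.6 | 52.8 |
| 3.00 | 30.9 | 69.2 |

(scatter of a reading: 1 percentage point)

- at the start none of the gas is in solution

- the best flask by amount of open intermediate, in percent of the substrate charged; "all alike" if 1.5 percentage points covers them all (Sunday's / Tuesday's / Friday's / Monday's / all alike)
- amount of open intermediate at the end, in percent of the substrate charged, Sunday's
- amount of open intermediate at the end, in percent of the substrate charged, Tuesday's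
- amount of open intermediate at the end, in percent of the substrate charged, Friday's
- amount of open intermediate at the end, in percent of the substrate charged, Monday's

So each run is read as a pseudo-first-order decay, and its first and last readings give a half-life of 3.21 min for autumn, 0.477 min for midnight and 1.73 min for noon. But the catalyst differs, so this reckoning takes the half-life as inversely proportional to free catalyst. At 0.14 mM that gives 1.60 min at 42 °C and 0.953 min at 59 °C, while noon, with 10 mM of substrate, stands somewhat longer at 1.73 min, a warning that the scaling is approximate. This reckoning assumes that the half-life shrinks by a constant factor per degree, reads that factor between 42 °C and 59 °C, and extrapolates it below them to 35 °C, so Sunday's is reckoned at 1.99 min: this is the half-life of the open intermediate, the time in which a flask's amount is divided by 2. Friday's, at 65 °C and so an extrapolation too, is reckoned at 0.793 min, and Monday's, at 50 °C and between the two temperatures, at 1.26 min.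

This reckoning adds the half-lives counted at each temperature of a flask, so the counts are 1.26 for Sunday's, 1.64 for Tuesday's, 3.15 for Friday's and 1.99 for Monday's. The fewest belong to Sunday's, and this reckoning leaves 41.8%, 32.2%, 11.3% and 25.2% in that order.

The forecast gives 42%, 33%, 12% and 25% in the same order, and says “Sunday's keeps the most.”

The flasks give 39.9%, 31.5%, 11.2% and 22.9%, with Sunday's the best. At the end of Sunday's, 85.9% of the catalyst stood free and 14.1% as catalyst intermediate. Sunday's result amounts to 1.32 half-lives, so its half-life on average was 1.89 min against the reckoned 1.99 min.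

    free catalyst + open intermediate ⇌ catalyst intermediate (K = 66.0 M⁻¹, k = 1300 M⁻¹ s⁻¹, Ea = 48.0 kJ mol⁻¹, ΔH = −18.0 kJ mol⁻¹)
    substrate → decomposition product (k = 2.70 × 10⁻⁴ s⁻¹, Ea = 110 kJ mol⁻¹)
    gas ⇌ reagent, rate k3*(csat - [reagent]) (kL = 18.0 s⁻¹)
    substrate + free catalyst → free catalyst + open intermediate (k = 8900 M⁻¹ s⁻¹, Ea = 17.0 kJ mol⁻¹)
    reagent + catalyst intermediate → free catalyst + target (k = 1600 M⁻¹ s⁻¹, Ea = 37.0 kJ mol⁻¹)
    (constants at 50 °C)

For a flask like Friday's with 0.035 mM of free catalyst, the same reckoning stretches the half-life from 0.793 min to 3.17 min, so 2.5 min counts 0.789 half-lives and is reckoned to leave 57.9%. The simulation gives 60.2%.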